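**Retrosynthetic overview**
1. The C5–O(aryl) bond is made last: SN2 (trans) opening of the anti diol epoxide 12 at C5 by the 6-oxide of the catechol chromone 17.
2. 12 comes from the trans-7,8-dihydrodiol 11 (7-OH-directed epoxidation), and 11 from the tetrahydro trans-diacetate 8 (C5 bromination, then elimination).
3. 8 comes from the achiral diene 5 by metal-free chiral-dioxirane epoxidation of C7=C8 (first stereocentres) and trans hydrolysis at C8.
4. Ring order: the carbocycle (ring A) is cyclohex-2-enone itself, and the pyranone ring is annulated onto it before any stereocentre exists. The aromatic chromone 17 is built separately by Claisen condensation and cyclodehydration.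

Assumption: 5-phenylpent-2-ynoic acid (2) is bought (otherwise one step from 4-phenylbut-1-yne, BuLi and CO2); locants C2–C8a in names and text are chromone numbers.

**Step 1**
Reactants: 1 cyclohex-2-en-1-one; 2 5-phenylpent-2-ynoic acid
Product: 5 2-(2-phenylethyl)-5,6-dihydro-4H-chromen-4-one, via acid chloride 3 (not isolated), via enol ynone 4 (not isolated)
Conditions: 2, (COCl)2, DMF (cat.), CH2Cl2, 0 °C→rt, evaporate; 1 (2.0 equiv), LiN(SiMe3)2 (2.0 equiv), THF, −78 °C, then 3, −78→0 °C; aq. NH4Cl; then Et2NH (0.2 equiv), EtOH, rt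
Reagents that add atoms: none
Why: Kinetic deprotonation of the enone gives the cross-conjugated lithium dienolate, which is C-acylated by the acid chloride (Claisen-type acylation, the second equivalent of enolate taking up the acidic proton of the product), and amine-catalysed 6-endo-dig oxa-Michael addition of the enol oxygen to the ynone (via the enaminone) closes the γ-pyrone; no stereocentre is formed.

**Step 2**
Reactants: 5 2-(2-phenylethyl)-5,6-dihydro-4H-chromen-4-one
Product: 6 (7R,8R)-7,8-epoxy-2-(2-phenylethyl)-5,6,7,8-tetrahydro-4H-chromen-4-one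
Conditions: L-glucose-derived enantiomer of Shi's spiro N-(4-methylphenyl)oxazolidinone ketone (0.25 equiv), KHSO5 (Oxone, 1.8 equiv), K2CO3, Bu4NHSO4 (cat.), DME–aq. K2CO3/AcOH buffer (pH 8–9), −10→0 °C
Reagents that add atoms: potassium peroxymonosulfate (KHSO5), [K+].[O-]S(=O)(=O)OO
Why: Proposed new method: a chiral dioxirane generated in situ from the ketone and KHSO5 (Shi-type epoxidation) is applied for the first time to the γ,δ-olefin of a 5,6-dihydro-4-pyranone dienone; electrophilic oxygen transfer through the spiro transition state should occur only at the disubstituted C7=C8 bond (the push–pull C4a=C8a and C2=C3 bonds are deactivated), with the planar pyranone π-system on C8 lying next to the catalyst's oxazolidinone as the aryl group does in the closest known cases (1,2-dihydronaphthalene, 2,2-dimethylchromenes, conjugated cis-dienes), so that the L-glucose-derived ketone is expected to set both first stereocentres as 7R,8R.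

**Step 3**
Reactants: 6 (7R,8R)-7,8-epoxy-2-(2-phenylethyl)-5,6,7,8-tetrahydro-4H-chromen-4-one
Product: 8 (7R,8S)-4-oxo-2-(2-phenylethyl)-5,6,7,8-tetrahydro-4H-chromene-7,8-diyl diacetate, via trans-diol 7 (not isolated)
Conditions: HClO4 (0.1 equiv), THF–H2O 3:1, 0 °C→rt; extract; then Ac2O, pyridine, DMAP (cat.), CH2Cl2, rt; recrystallise to raise ee
Reagents that add atoms: water, O; acetic anhydride, CC(=O)OC(C)=O
Why: Acid-catalysed (A-2) hydrolysis of a γ,δ-epoxy enone proceeds by SN2 attack of water at the allylic γ-carbon C8 with inversion (C7–O untouched), so the cis-epoxide gives the trans-(7R,8S)-diol without loss of ee, and DMAP-catalysed acetylation then masks both hydroxyls for the radical step.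

**Step 4**
Reactants: 8 (7R,8S)-4-oxo-2-(2-phenylethyl)-5,6,7,8-tetrahydro-4H-chromene-7,8-diyl diacetate
Product: 10 (7R,8S)-4-oxo-2-(2-phenylethyl)-7,8-dihydro-4H-chromene-7,8-diyl diacetate, via allylic bromide 9 (not isolated)
Conditions: NBS (1.05 equiv), AIBN (0.05 equiv), PhCF3, 80 °C; filter, concentrate; then DBU (1.5 equiv), THF, 0 °C
Reagents that add atoms: none
Why: Wohl–Ziegler bromination should take the C5 hydrogen because the resulting allyl radical ends on the oxygen-bearing C8a (a weaker, polarity-matched C–H than the side-chain benzylic CH2, while the acetoxy-bearing C8–H is deactivated), and DBU-mediated E2 loss of HBr then installs the C5=C6 olefin without touching C7 or C8, as in classical syntheses of arene trans-dihydrodiols.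

**Step 5**
Reactants: 10 (7R,8S)-4-oxo-2-(2-phenylethyl)-7,8-dihydro-4H-chromene-7,8-diyl diacetate
Product: 11 (7R,8S)-7,8-dihydroxy-2-(2-phenylethyl)-7,8-dihydro-4H-chromen-4-one
Conditions: K2CO3 (0.2 equiv), MeOH, 0 °C
Reagents that add atoms: none
Why: Carbonate-catalysed transesterification (Zemplén-type methanolysis) removes both acetates at 0 °C far faster than any base-induced elimination, and the trans-dihydrodiol is stable to base, so both stereocentres are kept.

**Step 6**
Reactants: 11 (7R,8S)-7,8-dihydroxy-2-(2-phenylethyl)-7,8-dihydro-4H-chromen-4-one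
Product: 12 (5R,6S,7S,8S)-5,6-epoxy-7,8-dihydroxy-2-(2-phenylethyl)-5,6,7,8-tetrahydro-4H-chromen-4-one
Conditions: mCPBA (purified, 3 equiv), THF, 0 °C→rt, Ar; cold dilute aq. NaOH wash; use at once
Reagents that add atoms: 3-chloroperoxybenzoic acid (mCPBA), OOC(=O)c1cccc(Cl)c1
Why: Henbest-type hydroxyl-directed Prilezhaev epoxidation: the allylic 7-OH of the diequatorial trans-diol hydrogen-bonds the peracid and delivers oxygen to its own face of the electron-rich C5=C6 bond, giving the anti diol epoxide (oxirane cis to 7-OH, trans to 8-OH) and so setting C5 and C6 by substrate control (the C7 label changes from R to S only through CIP priorities).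

**Step 7**
Reactants: 13 1-(2-hydroxy-4,5-dimethoxyphenyl)ethan-1-one; 14 ethyl 3-phenylpropanoate
Product: 17 6,7-dihydroxy-2-(2-phenylethyl)-4H-chromen-4-one, via diketone 15 (not isolated), via dimethoxychromone 16 (not isolated)
Conditions: NaH (4 equiv), THF, reflux; AcOH quench, concentrate; then 48% aq. HBr, AcOH, 120 °C
Reagents that add atoms: none
Why: Crossed Claisen condensation of the acetophenone dianion with the ester gives the 1,3-diketone, which hot HBr/AcOH cyclodehydrates to the chromone and then demethylates at both aryl methyl ethers (SN2 at methyl), the standard route to hydroxylated 2-(2-phenylethyl)chromones; no stereocentre is involved.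

**Step 8**
Reactants: 12 (5R,6S,7S,8S)-5,6-epoxy-7,8-dihydroxy-2-(2-phenylethyl)-5,6,7,8-tetrahydro-4H-chromen-4-one; 17 6,7-dihydroxy-2-(2-phenylethyl)-4H-chromen-4-one
Product: 18 7-hydroxy-2-(2-phenylethyl)-6-{[(5S,6S,7R,8S)-6,7,8-trihydroxy-4-oxo-2-(2-phenylethyl)-5,6,7,8-tetrahydro-4H-chromen-5-yl]oxy}-4H-chromen-4-one
Conditions: 17 (1.5 equiv), KOC(CH3)3 (3.0 equiv), degassed DMSO, rt, 15 min; then 12 (1.0 equiv), rt→40 °C, Ar; aq. NH4Cl
Reagents that add atoms: none
Why: In the catechol dianion the 6-oxide, which unlike the 7-oxide is not conjugated with the C4 carbonyl, is the more nucleophilic oxygen and opens the oxirane by SN2 at the allylic C5 (trans-diaxial, Fürst–Plattner) with inversion, so that C5 becomes S while the configurations at C6, C7 and C8 are untouched (the C7 label returns from S to R only through CIP priorities) and the product is the target.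

**Compound list**
1 | cyclohex-2-en-1-one | O=C1C=CCCC1 | starting material
2 | 5-phenylpent-2-ynoic acid | OC(=O)C#CCCc1ccccc1 | starting material
3 | 5-phenylpent-2-ynoyl chloride | ClC(=O)C#CCCc1ccccc1 | intermediate (not isolated)
4 | 1-(2-hydroxycyclohexa-1,3-dien-1-yl)-5-phenylpent-2-yn-1-one (enol form of the 6-acylcyclohexenone) | OC1=C(C(=O)C#CCCc2ccccc2)CCC=C1 | intermediate (not isolated)
5 | 2-(2-phenylethyl)-5,6-dihydro-4H-chromen-4-one (C7=C8 olefin, achiral) | O=C1C=C(CCc2ccccc2)OC2=C1CCC=C2 | intermediate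
6 | (7R,8R)-7,8-epoxy-2-(2-phenylethyl)-5,6,7,8-tetrahydro-4H-chromen-4-one | O=C1C=C(CCc2ccccc2)OC2=C1CC[C@H]3O[C@@H]23 | intermediate
7 | (7R,8S)-7,8-dihydroxy-2-(2-phenylethyl)-5,6,7,8-tetrahydro-4H-chromen-4-one (trans-diol) | O=C1C=C(CCc2ccccc2)OC2=C1CC[C@@H](O)[C@@H]2O | intermediate (not isolated)
8 | (7R,8S)-4-oxo-2-(2-phenylethyl)-5,6,7,8-tetrahydro-4H-chromene-7,8-diyl diacetate | O=C1C=C(CCc2ccccc2)OC2=C1CC[C@@H](OC(C)=O)[C@@H]2OC(C)=O | intermediate
9 | (7R,8S)-5-bromo-4-oxo-2-(2-phenylethyl)-5,6,7,8-tetrahydro-4H-chromene-7,8-diyl diacetate (mixture of C5 epimers) | O=C1C=C(CCc2ccccc2)OC2=C1C(Br)C[C@@H](OC(C)=O)[C@@H]2OC(C)=O | intermediate (not isolated)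
10 | (7R,8S)-4-oxo-2-(2-phenylethyl)-7,8-dihydro-4H-chromene-7,8-diyl diacetate | O=C1C=C(CCc2ccccc2)OC2=C1C=C[C@@H](OC(C)=O)[C@@H]2OC(C)=O | intermediate
11 | (7R,8S)-7,8-dihydroxy-2-(2-phenylethyl)-7,8-dihydro-4H-chromen-4-one (trans-dihydrodiol) | O=C1C=C(CCc2ccccc2)OC2=C1C=C[C@@H](O)[C@@H]2O | intermediate
12 | (5R,6S,7S,8S)-5,6-epoxy-7,8-dihydroxy-2-(2-phenylethyl)-5,6,7,8-tetrahydro-4H-chromen-4-one (oxirane cis to 7-OH, trans to 8-OH) | O=C1C=C(CCc2ccccc2)OC2=C1[C@H]3O[C@H]3[C@@H](O)[C@@H]2O | intermediate
13 | 1-(2-hydroxy-4,5-dimethoxyphenyl)ethan-1-one | CC(=O)c1cc(OC)c(OC)cc1O | starting material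
14 | ethyl 3-phenylpropanoate | CCOC(=O)CCc1ccccc1 | starting material
15 | 1-(2-hydroxy-4,5-dimethoxyphenyl)-5-phenylpentane-1,3-dione | O=C(CC(=O)CCc1ccccc1)c1cc(OC)c(OC)cc1O | intermediate (not isolated)
16 | 6,7-dimethoxy-2-(2-phenylethyl)-4H-chromen-4-one | COc1cc2oc(CCc3ccccc3)cc(=O)c2cc1OC | intermediate (not isolated)
17 | 6,7-dihydroxy-2-(2-phenylethyl)-4H-chromen-4-one | Oc1cc2oc(CCc3ccccc3)cc(=O)c2cc1O | intermediate
18 | 7-hydroxy-2-(2-phenylethyl)-6-{[(5S,6S,7R,8S)-6,7,8-trihydroxy-4-oxo-2-(2-phenylethyl)-5,6,7,8-tetrahydro-4H-chromen-5-yl]oxy}-4H-chromen-4-one | O=c1cc(CCc2ccccc2)oc2c1[C@H](Oc1cc3c(=O)cc(CCc4ccccc4)oc3cc1O)[C@@H](O)[C@@H](O)[C@@H]2O | target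

**Step count**
Total: 8 steps. Longest linear sequence: 7 steps (steps 1, 2, 3, 4, 5, 6, 8); step 7 is the convergent branch.

**Three steps most likely to fail, with fallbacks**

Step 2 (the new step). The olefin is electron-poor for a dioxirane, the ee on this substrate class is unknown, and the sense of induction is assigned only by analogy (if it proves opposite, the D-glucose-derived ketone is used). If the epoxidation of 5 is too slow or poorly selective, the same epoxide is reached by known chemistry, with the stereocentres set before the pyranone ring. Setting out from 1, the known primary-amine-salt-catalysed Weitz–Scheffer epoxidation of cyclohex-2-enone (9-amino-9-deoxy-epi-cinchona alkaloid bis(trifluoroacetate), 30% H2O2, dioxane, 30–50 °C; quinine- or quinidine-derived catalyst chosen for the 2R,3R sense) gives (2R,3R)-2,3-epoxycyclohexanone F1. Its kinetic lithium enolate (LiN(SiMe3)2, THF, −78 °C, deprotonation at C6) is C-acylated with acid chloride 3 to give 1-[(1R,6R)-2-hydroxy-7-oxabicyclo[4.1.0]hept-2-en-3-yl]-5-phenylpent-2-yn-1-one F2. Et2NH-catalysed 6-endo closure in EtOH (no acid, oxirane untouched) comes back to the route at 6.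

Step 4. Radical bromination may also attack the two side-chain CH2 groups, or the labile bromide may aromatise. In that case the olefin is introduced by hydride abstraction instead of radical substitution. Setting out from 8, DDQ (1.2 equiv, dioxane, 90 °C) removes hydride only from C5 (the one site that gives an allyl cation stabilised by O1), loss of H-6 gives the olefin, and the route is rejoined directly at 10. No new compound is formed.

Step 8. Alkylation at O7, double alkylation or air oxidation of the dianion may compete. In that case the 7-oxygen is blocked. Setting out from 17, allyl bromide with one equivalent of K2CO3 (acetone, rt) alkylates the more acidic 7-OH to give 6-hydroxy-2-(2-phenylethyl)-7-(prop-2-en-1-yloxy)-4H-chromen-4-one F3. Its single phenoxide (Cs2CO3, DMF, 40 °C) opens 12 at C5 to give 6-{[(5S,6S,7R,8S)-6,7,8-trihydroxy-4-oxo-2-(2-phenylethyl)-5,6,7,8-tetrahydro-4H-chromen-5-yl]oxy}-2-(2-phenylethyl)-7-(prop-2-en-1-yloxy)-4H-chromen-4-one F4. Pd(PPh3)4 with morpholine (THF, rt) removes the allyl group and comes back to the route at 18.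

**Further compounds**
F1 | step 2 | (2R,3R)-2,3-epoxycyclohexanone | O=C1CCC[C@H]2O[C@@H]12
F2 | step 2 | 1-[(1R,6R)-2-hydroxy-7-oxabicyclo[4.1.0]hept-2-en-3-yl]-5-phenylpent-2-yn-1-one | OC1=C(C(=O)C#CCCc2ccccc2)CC[C@H]2O[C@@H]12
F0 | step 4 | none | none
F3 | step 8 | 6-hydroxy-2-(2-phenylethyl)-7-(prop-2-en-1-yloxy)-4H-chromen-4-one | C=CCOc1cc2oc(CCc3ccccc3)cc(=O)c2cc1O
F4 | step 8 | 6-{[(5S,6S,7R,8S)-6,7,8-trihydroxy-4-oxo-2-(2-phenylethyl)-5,6,7,8-tetrahydro-4H-chromen-5-yl]oxy}-2-(2-phenylethyl)-7-(prop-2-en-1-yloxy)-4H-chromen-4-one | O=c1cc(CCc2ccccc2)oc2c1[C@H](Oc1cc3c(=O)cc(CCc4ccccc4)oc3cc1OCC=C)[C@@H](O)[C@@H](O)[C@@H]2O
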